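## The problem

The target is a germacranolide. A ten-membered carbocycle (C1–C10) carries a Z-trisubstituted C4=C5 alkene and an exocyclic C10=C14 methylene, and it is fused through the C6–C7 bond to a butenolide (O–C6, C7=C11, C12=O) whose alkene is tetrasubstituted and bears the C13 acetoxymethyl group. Rings of this size close reluctantly, and a tetrasubstituted butenolide alkene is the worst case for the usual lactone annulations, so ring formation and lactone formation are the two real obstacles. There are three stereocentres: C1 (S, free hydroxyl), C6 (R, lactone oxygen) and C8 (S, acetate). C6 and C8 flank the sp2 carbon C7 and can influence one another, whereas C1 is insulated from both by C9/C10 and by the C2–C5 chain. C1 and C8 therefore call for reagent control, and C6 is the one centre that may be left to the substrate (C8). Several groups are fragile: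

- the C13 acetate is allylic and sits on the butenolide α-carbon, so it is a leaving group towards nucleophiles and low-valent metals;
- the C6 hydrogen is γ to the lactone carbonyl and can epimerize through the furanolate;
- a free C8 hydroxyl can attack C12 and move the lactone from O6 to O8;
- the Z enal and Z alkene can isomerize, and the allylic C1 carbinol is acid-sensitive.

The acetates should therefore arrive late and the last steps must stay close to neutral. The enabling feature is that the unit O–C6–C7=C11–C12(=O) is an aldehyde (C6=O), an alkyne (C7≡C11, with C13 on C11) and carbon monoxide (C12) in disguise. Because C6–C7 belongs to both rings, joining these three components closes the carbocycle and the lactone together.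

## Retrosynthesis

Germacrane numbering is used in the discussion; systematic names are in the compound list.

**Endgame (22 back to 19).** Target 22 is traced to its C1 silyl ether 21 (one O–Si bond), 21 to diol 20 (two O–acyl bonds) and 20 to the tris-silyl ether 19 (two O–Si bonds). Carrying the acetates through the metal step was rejected. A C13 acetate would be a propargylic leaving group towards zerovalent nickel and a β-leaving group on the C11–nickel bond, and it could not be told apart from the C6 acetate used earlier. Two triethylsilyl ethers beside one tert-butyldimethylsilyl ether allow a clean differentiation. The forward steps need selective TES cleavage and acetylation without lactone migration.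

**Key disconnection (19 back to 16 and 17).** Three bonds are cut at once: C6–C7, C11–C12 and C12–O. This leads to the acyclic Z-enal ynal 16 and carbon monoxide 17. Cutting only the lactone C–O bond would leave both the medium ring and the tetrasubstituted alkene unsolved. Cutting a ring bond elsewhere (C8–C9, C3–C4) would leave the butenolide to be made by a separate sequence. The chosen cut removes both rings, the tetrasubstituted alkene and one stereocentre. The forward reaction must bond C6 to C7 rather than C11, attack one face of the aldehyde, and leave the Z alkene untouched.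

**Oxidation level at C6 (16 back to 14).** Enal 16 comes from allylic alcohol 15 and this from acetate 14. No skeletal bond is cut. The acetate is the one already present in commercial neryl acetate, so C6 needs no separate protection step. Its removal must spare three silyl ethers (hydride cleavage rather than methanolysis), and the oxidation must keep the Z geometry.

**C8 stereocentre (14 back to 11).** Bis-silyl ether 14 comes from propargylic alcohol 13, which comes from ynone 12 by cutting the C8–H bond, and 12 from the epimeric carbinol 11. An alkynyl ketone is among the best substrates for catalyst-controlled reduction. This choice frees the preceding C–C bond formation from any stereochemical demand.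

**C8–C9 bond (11 back to 7 and 10).** Cutting C8–C9 gives allylsilane 7 and ynal 10. The neighbouring cut C7–C8 (acetylide addition) would need a β,γ-unsaturated aldehyde that isomerizes readily. The allylsilane also delivers the C10=C14 methylene as it reacts. Ynal 10 comes in two steps from but-2-yne-1,4-diol 8 through monosilyl ether 9. The forward step needs only chemoselectivity for the aldehyde and survival of the silyl ethers.

**C1–C10 bond and C1 stereocentre (7 back to 4 and 5).** Silyl ether 7 comes from alcohol 6, which is cut at C1–C10 into aldehyde 4 and commercial 2-bromoallyltrimethylsilane 5. The alternative cut C1–C2 would need a chiral α-oxygenated aldehyde. The chosen cut sets C1 in the coupling itself under ligand control.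

**Nerol part (4 back to 1).** Aldehyde 4 is neryl acetate 1 with its distal alkene cleaved, by way of epoxide 2 and the transient diol 3. Neryl acetate supplies C2–C6, C15 and the Z C4=C5 alkene ready-made.

## Roads not taken

**Alternative 1: fragmentation of a bicyclic precursor.** The ten-membered ring is opened out of a fused five–seven ring system by breaking the C4–C10 bond. A C10 alkoxide formed with KOtBu expels an antiperiplanar C5 sulfonate, so that the C10 ketone and the C4=C5 alkene appear together in the cyclodecenone A1.

- Merits: the ring is not closed but released, so there is no entropic penalty. The Z geometry follows stereospecifically from the ring stereochemistry. The reaction type is well established. In certainty of ring formation and of alkene geometry this road is better than the chosen one.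
- Weak points for this target: the bicyclic precursor needs stereocentres at C4, C5 and C10 that exist only to be destroyed. In A1, C1–H is α and the C8 silyloxy group β to the new ketone, so the basic conditions invite epimerization and elimination. After A1 the C10 methylene, the whole butenolide (tetrasubstituted alkene, C13 oxygen) and both acetates are still missing.
- Comparison: the chosen plan sets brevity against this. One step makes both rings and brings in the last carbon from a linear precursor, at the price of an untested key reaction.

**Alternative 2: ring closure at C3–C4 by alkyl–alkenyl cross-coupling.** A C2=C3 vinyl group is hydroborated with 9-BBN and the C3 borane is coupled with a C4 Z-iodoalkene (Pd(dppf)Cl2, AsPh3, K3PO4). This gives the silyl ether A2, which has the same structure as compound 21 of the chosen route and is one deprotection from the target.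

- Merits: the Z geometry is fixed in the iodoalkene beforehand. The coupling is a known way to close rings. The closure comes very late on a fully functionalized substrate. In closeness of the key product to the target it is better than the chosen plan, which needs three steps after its key step.
- Weak points: zerovalent palladium meets two allylic acetates (C13, C8) and an allylic lactone C6–O bond next to the reacting iodoalkene. All three can ionize to allyl complexes. Aqueous phosphate threatens the acetates and the C6 configuration. Ten-membered rings are at the lower limit for this coupling. The tetrasubstituted butenolide must first be built intermolecularly by its own sequence.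
- Comparison: the chosen plan sets against this a precursor without sensitive esters and a butenolide made in the ring-closing step itself.

**Alternative 3: carbonyl-ene ring closure at C8–C9.** Me2AlCl activates a C8 aldehyde on the butenolide β-carbon. The methylene terminus of an isopropenyl group bonds to C8 while a C14 hydrogen moves to oxygen, giving the hydroxy lactone A3 with the C10=C14 methylene formed in the same event.

- Merits: the C8 carbinol and the exocyclic alkene come from one atom-economic step. The reaction type is known for ring closures. The nerol-derived half and the reagent-controlled C1 centre are shared with the chosen plan. A3 is two steps from the target. In precedent for the key reaction and in length of the endgame this road is at least as good as the chosen one.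
- Weak points: C8 is set only by the conformation of a medium-ring transition state, without a reagent handle. The C1 hydrogen is a competing ene donor. The aldehyde on an electron-poor butenolide and the allylic C13 acetate must both tolerate the aluminium Lewis acid. The butenolide aldehyde again needs a separate synthesis of the tetrasubstituted lactone.
- Comparison: the chosen plan sets against this catalyst control at C8 and the fact that no preformed butenolide is needed.

Key step: step 13

Remarks on the chemistry:

- The target's C4=C5 bond is Z (C3 and C6 cis), which is the nerol geometry. The stereodescriptors are 1S, 6R, 8S.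
- The sense of induction of the oxazoline–sulfonamide ligand in step 3 is to be assigned on the first run by Mosher ester analysis of 6. The antipodal ligand is used if required; the route is unchanged.
- IPr is 1,3-bis(2,6-diisopropylphenyl)imidazol-2-ylidene.

## Route

Step 1
Reactants: 1 neryl acetate
Product: 2 (2Z)-5-(3,3-dimethyloxiran-2-yl)-3-methylpent-2-en-1-yl acetate
Conditions: mCPBA (1.05 equiv), CH2Cl2, 0 °C
Reagents that add atoms: 3-chloroperoxybenzoic acid, O=C(OO)c1cccc(Cl)c1
Why: Prilezhaev epoxidation; the distal alkene is the more electron-rich one because the C4=C5 alkene is deactivated by the allylic acetate, so one equivalent of peracid should react at the distal site only. The epoxide stereocentre is irrelevant because it is destroyed in step 2.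

Step 2
Reactants: 2 (2Z)-5-(3,3-dimethyloxiran-2-yl)-3-methylpent-2-en-1-yl acetate
Product: 4 (2Z)-3-methyl-6-oxohex-2-en-1-yl acetate, via vicinal diol 3 (not isolated)
Conditions: HIO4·2H2O, THF/Et2O, 0 °C
Reagents that add atoms: none
Why: Acidic periodate opens the epoxide with water at the tertiary carbon to diol 3, which undergoes Malaprade glycol cleavage in the same flask; the aldehyde keeps the former epoxide oxygen and the water oxygen leaves in acetone. Acetate and Z alkene are inert under these conditions.

Step 3
Reactants: 4 (2Z)-3-methyl-6-oxohex-2-en-1-yl acetate; 5 2-bromoallyltrimethylsilane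
Product: 6 (2Z,6S)-6-hydroxy-3-methyl-7-[(trimethylsilyl)methyl]octa-2,7-dien-1-yl acetate
Conditions: CrCl2 (3 equiv), NiCl2 (2 mol %), N-[2-(4-isopropyl-4,5-dihydrooxazol-2-yl)-6-methylphenyl]methanesulfonamide (single enantiomer, 3.3 equiv), Et3N, THF, rt
Reagents that add atoms: none
Why: Asymmetric Nozaki–Hiyama–Kishi coupling of a 2-bromoalkene with an aliphatic aldehyde; nickel activates the C–Br bond, the alkenyl group passes to chromium and adds to the aldehyde only, leaving acetate and allylsilane untouched. The C1 stereocentre (chain C6, S) is set by the chiral sulfonamide ligand on chromium, since the substrate has no other stereocentre.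

Step 4
Reactants: 6 (2Z,6S)-6-hydroxy-3-methyl-7-[(trimethylsilyl)methyl]octa-2,7-dien-1-yl acetate
Product: 7 (2Z,6S)-6-[(tert-butyldimethylsilyl)oxy]-3-methyl-7-[(trimethylsilyl)methyl]octa-2,7-dien-1-yl acetate
Conditions: TBSCl, imidazole, DMF, rt
Reagents that add atoms: tert-butyldimethylsilyl chloride, CC(C)(C)[Si](C)(C)Cl
Why: Standard silylation of a secondary allylic alcohol; the imidazole-buffered medium avoids protodesilylation of the allylsilane and the stereocentre is not involved.

Step 5
Reactants: 8 but-2-yne-1,4-diol
Product: 9 4-[(triethylsilyl)oxy]but-2-yn-1-ol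
Conditions: TESCl (1 equiv), imidazole, 8 (5 equiv), DMF, 0 °C
Reagents that add atoms: chlorotriethylsilane, CC[Si](Cl)(CC)CC
Why: Statistical monosilylation of a symmetric diol; the large excess of the inexpensive diol keeps bis-silylation low and the diol is washed out with water.

Step 6
Reactants: 9 4-[(triethylsilyl)oxy]but-2-yn-1-ol
Product: 10 4-[(triethylsilyl)oxy]but-2-ynal
Conditions: MnO2, CH2Cl2, rt
Reagents that add atoms: none
Why: MnO2 oxidation of a propargylic alcohol to the ynal under neutral conditions that leave the primary silyl ether intact; the aldehyde is used without storage.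

Step 7
Reactants: 7 (2Z,6S)-6-[(tert-butyldimethylsilyl)oxy]-3-methyl-7-[(trimethylsilyl)methyl]octa-2,7-dien-1-yl acetate; 10 4-[(triethylsilyl)oxy]but-2-ynal
Product: 11 (2Z,6S,9RS)-6-[(tert-butyldimethylsilyl)oxy]-9-hydroxy-3-methyl-7-methylidene-12-[(triethylsilyl)oxy]dodec-2-en-10-yn-1-yl acetate
Conditions: BF3·OEt2 (1.1 equiv), CH2Cl2, −78 °C; quench with Et3N then aq. NaHCO3 at −78 °C
Reagents that add atoms: none
Why: Hosomi–Sakurai allylation; the methylene terminus of the allylsilane attacks the BF3-activated ynal and loss of the silyl group from the β-silyl cation forms C8–C9 and unveils the C10=C14 methylene. The C8 carbinol forms as an epimer mixture, which does not matter because it is oxidized next; low temperature and the buffered quench protect the silyl ethers.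

Step 8
Reactants: 11 (2Z,6S,9RS)-6-[(tert-butyldimethylsilyl)oxy]-9-hydroxy-3-methyl-7-methylidene-12-[(triethylsilyl)oxy]dodec-2-en-10-yn-1-yl acetate
Product: 12 (2Z,6S)-6-[(tert-butyldimethylsilyl)oxy]-3-methyl-7-methylidene-9-oxo-12-[(triethylsilyl)oxy]dodec-2-en-10-yn-1-yl acetate
Conditions: Dess–Martin periodinane, NaHCO3, CH2Cl2, 0 °C
Reagents that add atoms: none
Why: Dess–Martin oxidation of a secondary propargylic alcohol; the buffered, non-basic medium should leave the β,γ-alkene out of conjugation, and the ynone is reduced directly.

Step 9
Reactants: 12 (2Z,6S)-6-[(tert-butyldimethylsilyl)oxy]-3-methyl-7-methylidene-9-oxo-12-[(triethylsilyl)oxy]dodec-2-en-10-yn-1-yl acetate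
Product: 13 (2Z,6S,9S)-6-[(tert-butyldimethylsilyl)oxy]-9-hydroxy-3-methyl-7-methylidene-12-[(triethylsilyl)oxy]dodec-2-en-10-yn-1-yl acetate
Conditions: Ru[(S,S)-TsDPEN](p-cymene) (1 mol %, preformed amido complex), i-PrOH, rt
Reagents that add atoms: none
Why: Noyori asymmetric transfer hydrogenation of an alkynyl ketone, run base-free so that the β,γ-alkene does not migrate and the ynone is reduced at the carbonyl only. The C8 stereocentre (chain C9, S) is set by the catalyst, with the alkyne taking the place usually held by an aryl group; by analogy with simple alkynyl ketones the (S,S)-catalyst should give the S carbinol, and C1 is too remote to interfere.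

Step 10
Reactants: 13 (2Z,6S,9S)-6-[(tert-butyldimethylsilyl)oxy]-9-hydroxy-3-methyl-7-methylidene-12-[(triethylsilyl)oxy]dodec-2-en-10-yn-1-yl acetate
Product: 14 (2Z,6S,9S)-6-[(tert-butyldimethylsilyl)oxy]-3-methyl-7-methylidene-9,12-bis[(triethylsilyl)oxy]dodec-2-en-10-yn-1-yl acetate
Conditions: TESCl, imidazole, CH2Cl2, 0 °C
Reagents that add atoms: chlorotriethylsilane, CC[Si](Cl)(CC)CC
Why: Standard silylation of a secondary propargylic alcohol; C8 and C13 now carry the same labile group, to be removed together after the key step.

Step 11
Reactants: 14 (2Z,6S,9S)-6-[(tert-butyldimethylsilyl)oxy]-3-methyl-7-methylidene-9,12-bis[(triethylsilyl)oxy]dodec-2-en-10-yn-1-yl acetate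
Product: 15 (2Z,6S,9S)-6-[(tert-butyldimethylsilyl)oxy]-3-methyl-7-methylidene-9,12-bis[(triethylsilyl)oxy]dodec-2-en-10-yn-1-ol
Conditions: i-Bu2AlH (2.5 equiv), CH2Cl2, −78 °C; aq. potassium sodium tartrate
Reagents that add atoms: none
Why: Reductive cleavage of the acetate by the aluminium hydride at low temperature; this avoids the basic methanolysis that would endanger the primary triethylsilyl ether, and the alkyne is not hydroaluminated at −78 °C.

Step 12
Reactants: 15 (2Z,6S,9S)-6-[(tert-butyldimethylsilyl)oxy]-3-methyl-7-methylidene-9,12-bis[(triethylsilyl)oxy]dodec-2-en-10-yn-1-ol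
Product: 16 (2Z,6S,9S)-6-[(tert-butyldimethylsilyl)oxy]-3-methyl-7-methylidene-9,12-bis[(triethylsilyl)oxy]dodec-2-en-10-ynal
Conditions: MnO2, CH2Cl2, rt, exclusion of light
Reagents that add atoms: none
Why: MnO2 oxidation of the allylic alcohol to the enal; neryl-type alcohols are oxidized by this reagent with retention of the Z geometry, and nothing else in the molecule is oxidizable.

Step 13
Reactants: 16 (2Z,6S,9S)-6-[(tert-butyldimethylsilyl)oxy]-3-methyl-7-methylidene-9,12-bis[(triethylsilyl)oxy]dodec-2-en-10-ynal; 17 carbon monoxide
Product: 19 (1S,4Z,6R,8S)-1-[(tert-butyldimethylsilyl)oxy]-8,13-bis[(triethylsilyl)oxy]germacra-4,7(11),10(14)-trien-6,12-olide, via oxanickelacyclopentene 18 (not isolated)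
Conditions: Ni(cod)2 (1.1 equiv) and IPr (1.1 equiv) premixed, toluene, rt, slow addition of 16 (final 0.002 M); then CO (1 atm), rt
Reagents that add atoms: none
Why: Proposed new method: premixed Ni(cod)2/IPr (zerovalent nickel) should couple the C6 aldehyde and the C7≡C11 alkyne of 16 oxidatively to oxanickelacyclopentene 18 (C6–C7, Ni–O and Ni–C11 bonds), CO then inserts into the Ni–C11 bond and C12–O reductive elimination releases butenolide 19 with Ni(CO)3(IPr); the closest known reactions are the nickel-mediated reductive macrocyclization of ynals, the carbonylation of isolated oxanickelacyclopentenes to butenolides and the Ru3(CO)12- or Mo(CO)6-mediated hetero-Pauson–Khand reaction of short-tethered yne-aldehydes, but a medium ring and a lactone have not been closed together in this way. The ten-membered carbocycle closes in the exocyclic mode (C7 in the ring, C11 outside), and the five-membered lactone closes at C12–O by reductive elimination from the ring-expanded acyl nickelacycle. The required regiochemistry (C6 to C7, not to C11) is favoured by the bulky carbene, which keeps the larger alkyne substituent away from nickel, and by the smaller ring of the exocyclic mode. The new C6 stereocentre is set under substrate control by C8: with C8–H eclipsing the C7–C11 axis to avoid allylic strain with C13, the silyloxy group and C9 occupy opposite faces, and the ring is expected to close with C5 anti to C9, which is the 6R,8S (6α,8α) arrangement; this is the least secure point and both closures should be modelled beforehand. Chemoselectivity rests on the substrate: the β,β-disubstituted enal cannot enter the conjugate coupling mode, the C13 oxygen is a silyl ether so that neither propargylic oxidative addition nor β-elimination from the C11–Ni bond competes, and C10=C14 is only two atoms from the alkyne, too close for an all-carbon enyne cyclocarbonylation. CO is admitted only after the metallacycle has formed because it would otherwise saturate zerovalent nickel, and it is admitted at once at room temperature to outrun β-hydride elimination from the nickel alkoxide. Slow addition at high dilution suppresses oligomerization and keeps free carbene away from the enal; the Z C4=C5 geometry is not touched.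

Step 14
Reactants: 19 (1S,4Z,6R,8S)-1-[(tert-butyldimethylsilyl)oxy]-8,13-bis[(triethylsilyl)oxy]germacra-4,7(11),10(14)-trien-6,12-olide
Product: 20 (1S,4Z,6R,8S)-1-[(tert-butyldimethylsilyl)oxy]-8,13-dihydroxygermacra-4,7(11),10(14)-trien-6,12-olide
Conditions: PPTS (cat.), MeOH/CH2Cl2, 0 °C
Reagents that add atoms: none
Why: Acid-catalysed methanolysis; the primary and the secondary triethylsilyl ether cleave far faster than the hindered secondary tert-butyldimethylsilyl ether. The mildly acidic medium avoids base-induced migration of the lactone to the free C8 hydroxyl and epimerization at C6, and the diol is acetylated without delay.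

Step 15
Reactants: 20 (1S,4Z,6R,8S)-1-[(tert-butyldimethylsilyl)oxy]-8,13-dihydroxygermacra-4,7(11),10(14)-trien-6,12-olide
Product: 21 (1S,4Z,6R,8S)-8,13-diacetoxy-1-[(tert-butyldimethylsilyl)oxy]germacra-4,7(11),10(14)-trien-6,12-olide
Conditions: Ac2O, pyridine, DMAP (cat.), CH2Cl2, 0 °C
Reagents that add atoms: acetic anhydride, CC(=O)OC(C)=O
Why: Standard acetylation of a primary allylic and a secondary allylic alcohol; acylation at 0 °C is faster than any lactone migration and no stereocentre is touched.

Step 16
Reactants: 21 (1S,4Z,6R,8S)-8,13-diacetoxy-1-[(tert-butyldimethylsilyl)oxy]germacra-4,7(11),10(14)-trien-6,12-olide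
Product: 22 8α,13-diacetoxy-1α-hydroxygermacra-4,7(11),10(14)-trien-6α,12-olide
Conditions: HF·pyridine, pyridine, THF, 0 °C to rt
Reagents that add atoms: none
Why: Buffered fluoride cleavage of the silyl ether; HF·pyridine is non-basic and only weakly nucleophilic, so the two acetates and the acetoxymethyl butenolide (an SN2′ acceptor towards basic fluoride sources) should survive.

## Compound list

1 | neryl acetate, (2Z)-3,7-dimethylocta-2,6-dien-1-yl acetate | CC(C)=CCC/C(C)=C\COC(C)=O | starting material
2 | (2Z)-5-(3,3-dimethyloxiran-2-yl)-3-methylpent-2-en-1-yl acetate (racemic epoxide) | CC(=O)OC/C=C(/C)CCC1OC1(C)C | intermediate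
3 | (2Z)-6,7-dihydroxy-3,7-dimethyloct-2-en-1-yl acetate (racemic, not isolated) | CC(=O)OC/C=C(/C)CCC(O)C(C)(C)O | intermediate
4 | (2Z)-3-methyl-6-oxohex-2-en-1-yl acetate | CC(=O)OC/C=C(/C)CCC=O | intermediate
5 | 2-bromoallyltrimethylsilane, (2-bromoprop-2-en-1-yl)trimethylsilane | C=C(Br)C[Si](C)(C)C | starting material
6 | (2Z,6S)-6-hydroxy-3-methyl-7-[(trimethylsilyl)methyl]octa-2,7-dien-1-yl acetate | CC(=O)OC/C=C(/C)CC[C@H](O)C(=C)C[Si](C)(C)C | intermediate
7 | (2Z,6S)-6-[(tert-butyldimethylsilyl)oxy]-3-methyl-7-[(trimethylsilyl)methyl]octa-2,7-dien-1-yl acetate | CC(=O)OC/C=C(/C)CC[C@H](O[Si](C)(C)C(C)(C)C)C(=C)C[Si](C)(C)C | intermediate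
8 | but-2-yne-1,4-diol | OCC#CCO | starting material
9 | 4-[(triethylsilyl)oxy]but-2-yn-1-ol | OCC#CCO[Si](CC)(CC)CC | intermediate
10 | 4-[(triethylsilyl)oxy]but-2-ynal | O=CC#CCO[Si](CC)(CC)CC | intermediate
11 | (2Z,6S,9RS)-6-[(tert-butyldimethylsilyl)oxy]-9-hydroxy-3-methyl-7-methylidene-12-[(triethylsilyl)oxy]dodec-2-en-10-yn-1-yl acetate (C9 epimers) | CC(=O)OC/C=C(/C)CC[C@H](O[Si](C)(C)C(C)(C)C)C(=C)CC(O)C#CCO[Si](CC)(CC)CC | intermediate
12 | (2Z,6S)-6-[(tert-butyldimethylsilyl)oxy]-3-methyl-7-methylidene-9-oxo-12-[(triethylsilyl)oxy]dodec-2-en-10-yn-1-yl acetate | CC(=O)OC/C=C(/C)CC[C@H](O[Si](C)(C)C(C)(C)C)C(=C)CC(=O)C#CCO[Si](CC)(CC)CC | intermediate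
13 | (2Z,6S,9S)-6-[(tert-butyldimethylsilyl)oxy]-9-hydroxy-3-methyl-7-methylidene-12-[(triethylsilyl)oxy]dodec-2-en-10-yn-1-yl acetate | CC(=O)OC/C=C(/C)CC[C@H](O[Si](C)(C)C(C)(C)C)C(=C)C[C@H](O)C#CCO[Si](CC)(CC)CC | intermediate
14 | (2Z,6S,9S)-6-[(tert-butyldimethylsilyl)oxy]-3-methyl-7-methylidene-9,12-bis[(triethylsilyl)oxy]dodec-2-en-10-yn-1-yl acetate | CC(=O)OC/C=C(/C)CC[C@H](O[Si](C)(C)C(C)(C)C)C(=C)C[C@H](O[Si](CC)(CC)CC)C#CCO[Si](CC)(CC)CC | intermediate
15 | (2Z,6S,9S)-6-[(tert-butyldimethylsilyl)oxy]-3-methyl-7-methylidene-9,12-bis[(triethylsilyl)oxy]dodec-2-en-10-yn-1-ol | OC/C=C(/C)CC[C@H](O[Si](C)(C)C(C)(C)C)C(=C)C[C@H](O[Si](CC)(CC)CC)C#CCO[Si](CC)(CC)CC | intermediate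
16 | (2Z,6S,9S)-6-[(tert-butyldimethylsilyl)oxy]-3-methyl-7-methylidene-9,12-bis[(triethylsilyl)oxy]dodec-2-en-10-ynal | O=C/C=C(/C)CC[C@H](O[Si](C)(C)C(C)(C)C)C(=C)C[C@H](O[Si](CC)(CC)CC)C#CCO[Si](CC)(CC)CC | intermediate
17 | carbon monoxide | [C-]#[O+] | starting material
18 | oxanickelacyclopentene of divalent nickel bearing IPr: nickel bonded to O6 and C11, ring Ni–O–C6–C7=C11, fused at C6–C7 to the ten-membered ring (not isolated) | C=C1C[C@H](O[Si](CC)(CC)CC)C2=C(CO[Si](CC)(CC)CC)[Ni](=C3N(c4c(C(C)C)cccc4C(C)C)C=CN3c5c(C(C)C)cccc5C(C)C)O[C@@H]2/C=C(/C)CC[C@@H]1O[Si](C)(C)C(C)(C)C | intermediate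
19 | (1S,4Z,6R,8S)-1-[(tert-butyldimethylsilyl)oxy]-8,13-bis[(triethylsilyl)oxy]germacra-4,7(11),10(14)-trien-6,12-olide | C=C1C[C@H](O[Si](CC)(CC)CC)C2=C(CO[Si](CC)(CC)CC)C(=O)O[C@@H]2/C=C(/C)CC[C@@H]1O[Si](C)(C)C(C)(C)C | intermediate
20 | (1S,4Z,6R,8S)-1-[(tert-butyldimethylsilyl)oxy]-8,13-dihydroxygermacra-4,7(11),10(14)-trien-6,12-olide | C=C1C[C@H](O)C2=C(CO)C(=O)O[C@@H]2/C=C(/C)CC[C@@H]1O[Si](C)(C)C(C)(C)C | intermediate
21 | (1S,4Z,6R,8S)-8,13-diacetoxy-1-[(tert-butyldimethylsilyl)oxy]germacra-4,7(11),10(14)-trien-6,12-olide | C=C1C[C@H](OC(C)=O)C2=C(COC(C)=O)C(=O)O[C@@H]2/C=C(/C)CC[C@@H]1O[Si](C)(C)C(C)(C)C | intermediate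
22 | 8α,13-diacetoxy-1α-hydroxygermacra-4,7(11),10(14)-trien-6α,12-olide, (1S,4Z,6R,8S) | C=C1C[C@H](OC(C)=O)C2=C(COC(C)=O)C(=O)O[C@@H]2/C=C(/C)CC[C@@H]1O | target

## Step count and uncertain steps

Total step count: 16. Longest linear sequence: 14 steps (steps 1–4 and 7–16); steps 5 and 6 prepare ynal 10.

**Step 13 (key step).**

- Most likely failures: ring closure on the wrong aldehyde face (poor diastereoselection at C6, since the only control is the C8 centre acting through a medium-ring transition state); β-hydride elimination from the nickel alkoxide before carbonylation, which would give a dienone; oligomerization instead of ring closure.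
- Fallback (known reaction types only; sets out from 7, returns at 19): C6–C7 is closed by an intramolecular Nozaki–Hiyama–Kishi reaction and the lactone alkene by ring-closing metathesis.
  - Allylsilane 7 is added to 2-bromoacrolein (BF3·OEt2, −78 °C) to give (2Z,6S,9RS)-10-bromo-6-[(tert-butyldimethylsilyl)oxy]-9-hydroxy-3-methyl-7-methylideneundeca-2,10-dien-1-yl acetate F1.
  - Dess–Martin oxidation gives the α-bromo enone F2.
  - Corey–Bakshi–Shibata reduction with the (R)-oxazaborolidine and catecholborane gives the (9S)-bromo allylic alcohol F3 (the bromoalkenyl group acts as the large substituent).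
  - TESCl/imidazole gives the triethylsilyl ether F4, i-Bu2AlH the allylic alcohol F5, and MnO2 the Z-enal bromide F6.
  - CrCl2 with catalytic NiCl2 in THF/DMSO at high dilution closes the ten-membered ring to (1R,2Z,6S,9S)-6-[(tert-butyldimethylsilyl)oxy]-3-methyl-7,10-dimethylidene-9-[(triethylsilyl)oxy]cyclodec-2-en-1-ol F7.
  - Esterification with 2-{[(triethylsilyl)oxy]methyl}prop-2-enoic acid F8 (from 2-(hydroxymethyl)acrylic acid and TESCl) gives the acrylate F9. Carbodiimide/DMAP is used, or Mitsunobu conditions with inversion if the ring closure delivers the C6 epimer.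
  - Ring-closing metathesis with the second-generation Grubbs catalyst in hot toluene forms the tetrasubstituted C7=C11 bond and gives 19.

**Step 3.**

- Most likely failure: insufficient or opposite facial selectivity in the addition to the unbranched aldehyde.
- Fallback (sets out from 4 and 5, returns at 6): the coupling is run without chiral ligand (CrCl2, catalytic NiCl2, DMF) to give the racemic alcohol (2Z,6RS)-6-hydroxy-3-methyl-7-[(trimethylsilyl)methyl]octa-2,7-dien-1-yl acetate F10. Dess–Martin oxidation gives the enone (2Z)-3-methyl-6-oxo-7-[(trimethylsilyl)methyl]octa-2,7-dien-1-yl acetate F11. Corey–Bakshi–Shibata reduction with the (R)-oxazaborolidine (branched alkenyl group as the large substituent) then gives 6.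

**Step 7.**

- Most likely failures: Lewis-acid-induced loss of the primary triethylsilyl ether of 10, or protodesilylation of the allylsilane before C–C bond formation.
- Fallback (sets out from 7, returns at 11): the polarity of the allyl unit is reversed to an allylchromium reagent, which needs no Lewis acid. NBS (propylene oxide, CH2Cl2, −78 °C) bromodesilylates 7 with allylic transposition to (2Z,6S)-7-(bromomethyl)-6-[(tert-butyldimethylsilyl)oxy]-3-methylocta-2,7-dien-1-yl acetate F12. Nozaki–Hiyama allylation of ynal 10 with F12 and CrCl2 in THF gives 11; both termini of the allyl unit lead to the same connectivity.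

**Step 9.**

- Most likely failures: migration of the C10=C14 alkene into conjugation with the ynone during oxidation or reduction, or incomplete catalyst control.
- Fallback (sets out from 7 and 10, returns at 13): the ketone stage is bypassed. The C8 centre is set in the C–C bond-forming step by a catalytic enantioselective Hosomi–Sakurai reaction with a tartrate-derived chiral (acyloxy)borane (EtCN, −78 °C). No new compound arises.

## Further compounds

F1 | step 13 | (2Z,6S,9RS)-10-bromo-6-[(tert-butyldimethylsilyl)oxy]-9-hydroxy-3-methyl-7-methylideneundeca-2,10-dien-1-yl acetate | CC(=O)OC/C=C(/C)CC[C@H](O[Si](C)(C)C(C)(C)C)C(=C)CC(O)C(Br)=C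
F2 | step 13 | (2Z,6S)-10-bromo-6-[(tert-butyldimethylsilyl)oxy]-3-methyl-7-methylidene-9-oxoundeca-2,10-dien-1-yl acetate | CC(=O)OC/C=C(/C)CC[C@H](O[Si](C)(C)C(C)(C)C)C(=C)CC(=O)C(Br)=C
F3 | step 13 | (2Z,6S,9S)-10-bromo-6-[(tert-butyldimethylsilyl)oxy]-9-hydroxy-3-methyl-7-methylideneundeca-2,10-dien-1-yl acetate | CC(=O)OC/C=C(/C)CC[C@H](O[Si](C)(C)C(C)(C)C)C(=C)C[C@H](O)C(Br)=C
F4 | step 13 | (2Z,6S,9S)-10-bromo-6-[(tert-butyldimethylsilyl)oxy]-3-methyl-7-methylidene-9-[(triethylsilyl)oxy]undeca-2,10-dien-1-yl acetate | CC(=O)OC/C=C(/C)CC[C@H](O[Si](C)(C)C(C)(C)C)C(=C)C[C@H](O[Si](CC)(CC)CC)C(Br)=C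
F5 | step 13 | (2Z,6S,9S)-10-bromo-6-[(tert-butyldimethylsilyl)oxy]-3-methyl-7-methylidene-9-[(triethylsilyl)oxy]undeca-2,10-dien-1-ol | OC/C=C(/C)CC[C@H](O[Si](C)(C)C(C)(C)C)C(=C)C[C@H](O[Si](CC)(CC)CC)C(Br)=C
F6 | step 13 | (2Z,6S,9S)-10-bromo-6-[(tert-butyldimethylsilyl)oxy]-3-methyl-7-methylidene-9-[(triethylsilyl)oxy]undeca-2,10-dienal | O=C/C=C(/C)CC[C@H](O[Si](C)(C)C(C)(C)C)C(=C)C[C@H](O[Si](CC)(CC)CC)C(Br)=C
F7 | step 13 | (1R,2Z,6S,9S)-6-[(tert-butyldimethylsilyl)oxy]-3-methyl-7,10-dimethylidene-9-[(triethylsilyl)oxy]cyclodec-2-en-1-ol | C=C1C[C@H](O[Si](CC)(CC)CC)C(=C)[C@H](O)/C=C(/C)CC[C@@H]1O[Si](C)(C)C(C)(C)C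
F8 | step 13 | 2-{[(triethylsilyl)oxy]methyl}prop-2-enoic acid | C=C(CO[Si](CC)(CC)CC)C(=O)O
F9 | step 13 | (1R,2Z,6S,9S)-6-[(tert-butyldimethylsilyl)oxy]-3-methyl-7,10-dimethylidene-9-[(triethylsilyl)oxy]cyclodec-2-en-1-yl 2-{[(triethylsilyl)oxy]methyl}prop-2-enoate | C=C1C[C@H](O[Si](CC)(CC)CC)C(=C)[C@H](OC(=O)C(=C)CO[Si](CC)(CC)CC)/C=C(/C)CC[C@@H]1O[Si](C)(C)C(C)(C)C
F10 | step 3 | (2Z,6RS)-6-hydroxy-3-methyl-7-[(trimethylsilyl)methyl]octa-2,7-dien-1-yl acetate | CC(=O)OC/C=C(/C)CCC(O)C(=C)C[Si](C)(C)C
F11 | step 3 | (2Z)-3-methyl-6-oxo-7-[(trimethylsilyl)methyl]octa-2,7-dien-1-yl acetate | CC(=O)OC/C=C(/C)CCC(=O)C(=C)C[Si](C)(C)C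
F12 | step 7 | (2Z,6S)-7-(bromomethyl)-6-[(tert-butyldimethylsilyl)oxy]-3-methylocta-2,7-dien-1-yl acetate | CC(=O)OC/C=C(/C)CC[C@H](O[Si](C)(C)C(C)(C)C)C(=C)CBr
F0 | step 9 | none | none
A1 | alternative 1 | ten-membered (4Z)-4-en-10-one with C1 tert-butyldimethylsilyloxy, C6 4-methoxybenzyloxy, C7 ethylene ketal and C8 triethylsilyloxy groups | O=C1C[C@H](O[Si](CC)(CC)CC)C2(OCCO2)[C@H](OCc3ccc(OC)cc3)/C=C(/C)CC[C@@H]1O[Si](C)(C)C(C)(C)C
A2 | alternative 2 | (1S,4Z,6R,8S)-8,13-diacetoxy-1-[(tert-butyldimethylsilyl)oxy]germacra-4,7(11),10(14)-trien-6,12-olide | C=C1C[C@H](OC(C)=O)C2=C(COC(C)=O)C(=O)O[C@@H]2/C=C(/C)CC[C@@H]1O[Si](C)(C)C(C)(C)C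
A3 | alternative 3 | (1S,4Z,6R,8S)-13-acetoxy-1-[(tert-butyldimethylsilyl)oxy]-8-hydroxygermacra-4,7(11),10(14)-trien-6,12-olide | C=C1C[C@H](O)C2=C(COC(C)=O)C(=O)O[C@@H]2/C=C(/C)CC[C@@H]1O[Si](C)(C)C(C)(C)C
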